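**Retrosynthetic overview**
- Last bond: O1–C8a of the dihydropyranone (a vinylogous-ester C–O bond), closed by cyclodehydration of a δ-hydroxy triketone; C2 comes from the chiral pool and is retained.
- Quaternary C8: enantioselective dearomative C-geranylation at the methyl-bearing carbon of a fully substituted acylphloroglucinol.
- Acylphloroglucinol: C-prenylation, preceded by Houben–Hoesch acylation of 2,4,6-trihydroxytoluene with (S)-3-hydroxybutanenitrile.
- Ring order: the carbocycle is bought as the arene, dearomatised in step 3, and the pyranone ring is closed last.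

Assumption: (S)-3-hydroxybutanenitrile (≥98% ee) is bought as a chiral-pool building block. The dearomatised compounds are drawn as one enol tautomer, so the CIP letter of the quaternary carbon changes from S (open triketone) to R (target) with no change in its spatial arrangement.

**Step 1**
Reactants: 1 2-methylbenzene-1,3,5-triol (2,4,6-trihydroxytoluene); 2 (3S)-3-hydroxybutanenitrile
Product: 4 (3S)-3-hydroxy-1-(2,4,6-trihydroxy-3-methylphenyl)butan-1-one, via ketiminium chloride 3 (not isolated)
Conditions: HCl (g), Et2O, 0 °C, 24 h; then H2O, 50 °C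
Reagents that add atoms: water, O
Why: Houben–Hoesch acylation, in which the HCl-activated nitrile attacks one of the two equivalent free positions of the electron-rich triol, the ketiminium salt blocks a second acylation, and mild hydrolysis gives the ketone without touching the carbinol carbon, so (S) is carried over from the chiral pool.

**Step 2**
Reactants: 4 (3S)-3-hydroxy-1-(2,4,6-trihydroxy-3-methylphenyl)butan-1-one; 5 1-bromo-3-methylbut-2-ene (prenyl bromide)
Product: 6 (3S)-3-hydroxy-1-[2,4,6-trihydroxy-3-methyl-5-(3-methylbut-2-en-1-yl)phenyl]butan-1-one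
Conditions: KOH (1.05 equiv), H2O, 0 °C
Reagents that add atoms: none
Why: SN2 C-alkylation of the ambident phenolate in water (hydrogen bonding to oxygen favours C- over O-attack) at C5, the only ring carbon that can rearomatise, with one equivalent of cold dilute base limiting over-alkylation and sparing the β-hydroxy ketone.

**Step 3**
Reactants: 6 (3S)-3-hydroxy-1-[2,4,6-trihydroxy-3-methyl-5-(3-methylbut-2-en-1-yl)phenyl]butan-1-one; 7 (2E)-3,7-dimethylocta-2,6-dien-1-yl acetate (geranyl acetate)
Product: 8 (6S)-6-[(2E)-3,7-dimethylocta-2,6-dien-1-yl]-3,5-dihydroxy-2-[(3S)-3-hydroxybutanoyl]-6-methyl-4-(3-methylbut-2-en-1-yl)cyclohexa-2,4-dien-1-one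
Conditions: Pd2(dba)3·CHCl3 (2.5 mol%), (R,R)-DACH-phenyl Trost ligand (7.5 mol%), Et3N (2.5 equiv), degassed THF, 0 °C
Reagents that add atoms: none
Why: Proposed new method: Pd/Trost-ligand-catalysed enantioselective dearomative C-geranylation of a fully substituted acylphloroglucinol, in which ionisation of 7 gives a π-geranyl-Pd cation and the ammonium phenolate of 6 attacks outer-sphere through its methyl-bearing carbon (the less hindered of the two doubly oxygen-flanked carbons) at the CH2 terminus (linear, E kept because capture outruns η3–η1 isomerisation), O-allylation being reversible under Pd and no uncatalysed background existing for an acetate, while the chiral pocket differentiates the two faces of the flat nucleophile because its flanks differ (chelated acyl side versus prenyl side) and so sets the quaternary centre; the closest known reaction types are Pd-catalysed asymmetric allylic-alkylation dearomatisation of naphthols and phenols, asymmetric linear prenylation/geranylation of oxindole enolates, and racemic dearomative allylation of acylphloroglucinols.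

**Step 4**
Reactants: 8 (6S)-6-[(2E)-3,7-dimethylocta-2,6-dien-1-yl]-3,5-dihydroxy-2-[(3S)-3-hydroxybutanoyl]-6-methyl-4-(3-methylbut-2-en-1-yl)cyclohexa-2,4-dien-1-one
Product: 10 (2S,8R)-8-[(2E)-3,7-dimethylocta-2,6-dien-1-yl]-5-hydroxy-2,8-dimethyl-6-(3-methylbut-2-en-1-yl)-2,3-dihydro-4H-chromene-4,7(8H)-dione, via cyclic hemiketal 9 (not isolated)
Conditions: CSA (10 mol%), 4 Å MS, CH2Cl2, 0 °C → rt
Reagents that add atoms: none
Why: Acid-catalysed cyclodehydration of a δ-hydroxy-β-diketone (hemiketalisation then vinylogous dehydration to the 2,3-dihydro-4H-pyran-4-one), in which the side-chain hydroxyl adds to the ring C1 ketone next to the quaternary carbon (the acyl C=O is chelated by the 3-OH on the other side, which points the chain toward C1, the sense in which related 6,6-dialkyl-2-acyl triketones close), and because the new C–O bond is made to the ring carbon the carbinol C–O bond is never broken, so C2 keeps (S), the quaternary centre is untouched, and any 9 or 10 formed early from 8 converges on the same product.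

**Compound list**
1 | 2-methylbenzene-1,3,5-triol (2,4,6-trihydroxytoluene) | Cc1c(O)cc(O)cc1O | starting material
2 | (3S)-3-hydroxybutanenitrile | C[C@H](O)CC#N | starting material
3 | (3S)-3-hydroxy-1-(2,4,6-trihydroxy-3-methylphenyl)butan-1-iminium chloride | C[C@H](O)CC(=[NH2+])c1c(O)cc(O)c(C)c1O.[Cl-] | intermediate
4 | (3S)-3-hydroxy-1-(2,4,6-trihydroxy-3-methylphenyl)butan-1-one | C[C@H](O)CC(=O)c1c(O)cc(O)c(C)c1O | intermediate
5 | 1-bromo-3-methylbut-2-ene (prenyl bromide) | CC(C)=CCBr | starting material
6 | (3S)-3-hydroxy-1-[2,4,6-trihydroxy-3-methyl-5-(3-methylbut-2-en-1-yl)phenyl]butan-1-one | C[C@H](O)CC(=O)c1c(O)c(C)c(O)c(CC=C(C)C)c1O | intermediate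
7 | (2E)-3,7-dimethylocta-2,6-dien-1-yl acetate (geranyl acetate) | CC(C)=CCC/C(C)=C/COC(C)=O | starting material
8 | (6S)-6-[(2E)-3,7-dimethylocta-2,6-dien-1-yl]-3,5-dihydroxy-2-[(3S)-3-hydroxybutanoyl]-6-methyl-4-(3-methylbut-2-en-1-yl)cyclohexa-2,4-dien-1-one | CC(C)=CCC/C(C)=C/C[C@@]1(C)C(O)=C(CC=C(C)C)C(O)=C(C(=O)C[C@H](C)O)C1=O | intermediate
9 | (2S,8S)-8-[(2E)-3,7-dimethylocta-2,6-dien-1-yl]-5,7,8a-trihydroxy-2,8-dimethyl-6-(3-methylbut-2-en-1-yl)-2,3,8,8a-tetrahydro-4H-chromen-4-one (cyclic hemiketal of 8; both 8a-epimers) | CC(C)=CCC/C(C)=C/C[C@@]1(C)C(O)=C(CC=C(C)C)C(O)=C2C(=O)C[C@H](C)OC12O | intermediate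
10 | (2S,8R)-8-[(2E)-3,7-dimethylocta-2,6-dien-1-yl]-5-hydroxy-2,8-dimethyl-6-(3-methylbut-2-en-1-yl)-2,3-dihydro-4H-chromene-4,7(8H)-dione | CC(C)=CCC/C(C)=C/C[C@@]1(C)C(=O)C(CC=C(C)C)=C(O)C2=C1O[C@@H](C)CC2=O | target

**Totals**
Total step count: 4. Longest linear sequence: 4 (1 → 4 → 6 → 8 → 10).

**Three steps most likely to fail**

Step 3 (the proposed new step). Risks are low enantioselectivity, attack at the prenyl-bearing carbon, over-allylation and E/Z leakage. Which ligand antipode gives the (6S) centre cannot be predicted and must be assigned on the first run; the (S,S)-ligand is the remedy if the epimer forms. The fallback uses known chemistry, sets out from 6 and comes back at 8. It is the classical base-mediated dearomative C-alkylation with geranyl bromide (NaOMe, MeOH, 0 °C), which is not face-selective and gives 8 together with (6R)-6-[(2E)-3,7-dimethylocta-2,6-dien-1-yl]-3,5-dihydroxy-2-[(3S)-3-hydroxybutanoyl]-6-methyl-4-(3-methylbut-2-en-1-yl)cyclohexa-2,4-dien-1-one F1. Because the side chain is enantiopure, the two are diastereomers and are separated by preparative HPLC. If they co-elute, the mixture is taken through step 4 and 10 is separated from the more rigid bicyclic (2S,8S)-8-[(2E)-3,7-dimethylocta-2,6-dien-1-yl]-5-hydroxy-2,8-dimethyl-6-(3-methylbut-2-en-1-yl)-2,3-dihydro-4H-chromene-4,7(8H)-dione F2.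

Step 1. Hoesch acylation with a free β-hydroxy nitrile is not established here. Risks are Pinner-type consumption of the nitrile, and dehydration to the crotonyl ketone during hydrolysis followed by closure to a racemic chromanone. The fallback sets out from 1 and comes back at 4, replacing electrophilic acylation by an aryllithium/Weinreb ketone synthesis. 1 is protected (MOMCl, NaH, DMF) as 1,3,5-tris(methoxymethoxy)-2-methylbenzene F3, which is lithiated between two OMOM groups (n-BuLi, THF, 0 °C) to [2,4,6-tris(methoxymethoxy)-3-methylphenyl]lithium F4. Separately, ethyl (S)-3-hydroxybutanoate is converted (MeNHOMe·HCl, i-PrMgCl) into (3S)-3-hydroxy-N-methoxy-N-methylbutanamide F5 and silylated (TBSCl, imidazole) to (3S)-3-[(tert-butyldimethylsilyl)oxy]-N-methoxy-N-methylbutanamide F6. Addition of the aryllithium to this amide gives (3S)-3-[(tert-butyldimethylsilyl)oxy]-1-[2,4,6-tris(methoxymethoxy)-3-methylphenyl]butan-1-one F7, and HCl in MeOH removes the MOM and TBS groups to give 4.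

Step 2. Mono-C-prenylation of acylphloroglucinols is typically low-yielding; competitors are O-prenylation, dearomative attack at the methyl-bearing carbon and double alkylation. The fallback sets out from 4 and comes back at 6. It is an acid-mediated Friedel–Crafts prenylation with 2-methylbut-3-en-2-ol (BF3·OEt2, dioxane, rt), that is, electrophilic aromatic substitution by a prenyl cation instead of phenolate SN2. Under acid, O-alkylation is reversible and only C5 can rearomatise. It makes no new compound.

**Further compounds**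
F1 | step 3 | (6R)-6-[(2E)-3,7-dimethylocta-2,6-dien-1-yl]-3,5-dihydroxy-2-[(3S)-3-hydroxybutanoyl]-6-methyl-4-(3-methylbut-2-en-1-yl)cyclohexa-2,4-dien-1-one | CC(C)=CCC/C(C)=C/C[C@]1(C)C(O)=C(CC=C(C)C)C(O)=C(C(=O)C[C@H](C)O)C1=O
F2 | step 3 | (2S,8S)-8-[(2E)-3,7-dimethylocta-2,6-dien-1-yl]-5-hydroxy-2,8-dimethyl-6-(3-methylbut-2-en-1-yl)-2,3-dihydro-4H-chromene-4,7(8H)-dione | CC(C)=CCC/C(C)=C/C[C@]1(C)C(=O)C(CC=C(C)C)=C(O)C2=C1O[C@@H](C)CC2=O
F3 | step 1 | 1,3,5-tris(methoxymethoxy)-2-methylbenzene | Cc1c(OCOC)cc(OCOC)cc1OCOC
F4 | step 1 | [2,4,6-tris(methoxymethoxy)-3-methylphenyl]lithium | [Li]c1c(OCOC)cc(OCOC)c(C)c1OCOC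
F5 | step 1 | (3S)-3-hydroxy-N-methoxy-N-methylbutanamide | C[C@H](O)CC(=O)N(C)OC
F6 | step 1 | (3S)-3-[(tert-butyldimethylsilyl)oxy]-N-methoxy-N-methylbutanamide | C[C@H](O[Si](C)(C)C(C)(C)C)CC(=O)N(C)OC
F7 | step 1 | (3S)-3-[(tert-butyldimethylsilyl)oxy]-1-[2,4,6-tris(methoxymethoxy)-3-methylphenyl]butan-1-one | C[C@H](O[Si](C)(C)C(C)(C)C)CC(=O)c1c(OCOC)cc(OCOC)c(C)c1OCOC
F0 | step 2 | none | none
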